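**Strategy.** Everything rests on the C9–C10 bond. Ring A carries its C3 oxygen para to the methyl-bearing quaternary C10 and an oxidised carbon (C19) on C4, so ring A is treated as a latent 5-methylsalicylate whose para carbon is bonded to C9 of ring B. One iridium-catalysed intramolecular allylic alkylation lets the salicylate phenolate attack a tethered allyl unit through that para carbon: it forms C9–C10, closes ring B, dearomatises ring A to a 4-carbomethoxy cyclohexadienone and sets C9 and C10. The precursor is methyl 2-hydroxy-5-methylbenzoate whose C6 carries a CH2CH2 tether ending in a dioxolane-protected C8 ketone and an (E)-allylic methyl carbonate.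

Key step: step 11

Assumption: the sense of induction of the iridium catalyst is carried over from intermolecular branched-selective allylations, which assigns the (R,R,Ra) ligand to the (9S,10S) dienone 17; should the sense prove opposite, the mirror-image ligand is used and nothing else changes. Terpenoid carbons are numbered as in labdanes throughout.

**Step 1**
Reactants: 1 2,3-dimethylbenzoic acid
Product: 2 6-hydroxy-2,3-dimethylbenzoic acid
Conditions: Pd(OAc)2 (10 mol %), KOAc (2 equiv), 1,4-benzoquinone (promoter), O2 (1 atm), DMA, 115 °C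
Reagents that add atoms: dioxygen (O=O)
Why: Carboxylate-directed cyclopalladation by divalent palladium followed by oxygenation with O2 (ortho C–H hydroxylation of benzoic acids) can only take place at C6, the single free ortho position.

**Step 2**
Reactants: 2 6-hydroxy-2,3-dimethylbenzoic acid; 3 iodomethane
Product: 4 methyl 6-methoxy-2,3-dimethylbenzoate
Conditions: MeI (3 equiv), K2CO3 (3 equiv), DMF, 40 °C
Reagents that add atoms: iodomethane (CI)
Why: Double SN2 O-methylation (Williamson etherification and carboxylate alkylation) masks the phenol for the carbanion chemistry and installs the methyl ester in one operation.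

**Step 3**
Reactants: 4 methyl 6-methoxy-2,3-dimethylbenzoate; 5 allyl bromide
Product: 7 methyl 2-(but-3-en-1-yl)-6-methoxy-3-methylbenzoate, via benzylic organolithium 6 (not isolated)
Conditions: LiN(i-Pr)2 (1.2 equiv), THF, −78 °C; allyl bromide (1.5 equiv), −78 → −40 °C
Reagents that add atoms: allyl bromide (C=CCBr)
Why: Lateral lithiation of an ortho-toluate removes a proton only from the methyl group ortho to the ester (the anion is an extended ester enolate), and SN2 alkylation by allyl bromide at low temperature outruns self-condensation.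

**Step 4**
Reactants: 7 methyl 2-(but-3-en-1-yl)-6-methoxy-3-methylbenzoate
Product: 8 methyl 2-(but-3-en-1-yl)-6-hydroxy-3-methylbenzoate
Conditions: BCl3 (1.5 equiv), CH2Cl2, −78 → 0 °C; aq NaHCO3
Reagents that add atoms: none
Why: BCl3 cleaves an aryl methyl ether ortho to a carbonyl group through a six-membered boron chelate at low temperature and leaves the methyl ester and the terminal alkene untouched.

**Step 5**
Reactants: 8 methyl 2-(but-3-en-1-yl)-6-hydroxy-3-methylbenzoate
Product: 9 methyl 6-hydroxy-3-methyl-2-(3-oxopropyl)benzoate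
Conditions: K2OsO4·2H2O (2 mol %), NaIO4 (4 equiv), 2,6-lutidine, dioxane/H2O (3:1), rt
Reagents that add atoms: sodium periodate ([Na+].[O-]I(=O)(=O)=O), terminal oxidant whose oxygen is relayed by the osmium catalyst
Why: Lemieux–Johnson cleavage (osmate dihydroxylation, then periodate glycol cleavage) turns the terminal alkene into the aldehyde without ozone, which could attack the phenol.

**Step 6**
Reactants: 9 methyl 6-hydroxy-3-methyl-2-(3-oxopropyl)benzoate; 10 vinylmagnesium bromide
Product: 11 methyl 6-hydroxy-2-(3-hydroxypent-4-en-1-yl)-3-methylbenzoate (racemic)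
Conditions: CH2=CHMgBr (2.3 equiv), THF, −78 → −40 °C; aq NH4Cl
Reagents that add atoms: vinylmagnesium bromide (C=C[Mg]Br)
Why: Grignard 1,2-addition to the aldehyde, in which the first equivalent forms the phenolate and thereby deactivates the hindered 2,6-disubstituted benzoate; the new stereocentre is removed in step 7.

**Step 7**
Reactants: 11 methyl 6-hydroxy-2-(3-hydroxypent-4-en-1-yl)-3-methylbenzoate
Product: 12 methyl 6-hydroxy-3-methyl-2-(3-oxopent-4-en-1-yl)benzoate
Conditions: Dess–Martin periodinane (1.2 equiv), NaHCO3, CH2Cl2, 0 °C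
Reagents that add atoms: none
Why: Dess–Martin oxidation of the secondary allylic alcohol under buffered, non-basic conditions should give the vinyl ketone without conjugate addition of the hydrogen-bonded, electron-poor phenol.

**Step 8**
Reactants: 12 methyl 6-hydroxy-3-methyl-2-(3-oxopent-4-en-1-yl)benzoate
Product: 13 methyl 2-[2-(2-ethenyl-1,3-dioxolan-2-yl)ethyl]-6-hydroxy-3-methylbenzoate
Conditions: (Me3SiOCH2)2 (2.5 equiv), TMSOTf (5 mol %), CH2Cl2, −78 → −30 °C; pyridine; aq NaHCO3/MeOH
Reagents that add atoms: 1,2-bis(trimethylsilyloxy)ethane (C[Si](C)(C)OCCO[Si](C)(C)C)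
Why: Noyori ketalisation under aprotic silyl triflate catalysis at low temperature converts enones into dioxolanes without double-bond migration, driven by formation of the disiloxane; any aryl silyl ether is cleaved in the work-up.

**Step 9**
Reactants: 14 (Z)-but-2-ene-1,4-diol
Product: 15 (Z)-but-2-ene-1,4-diyl dimethyl bis(carbonate)
Conditions: ClCO2Me (2.5 equiv), pyridine (3 equiv), CH2Cl2, 0 °C → rt
Reagents that add atoms: methyl chloroformate (COC(=O)Cl)
Why: Standard acylation of both primary hydroxy groups with a chloroformate.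

**Step 10**
Reactants: 13 methyl 2-[2-(2-ethenyl-1,3-dioxolan-2-yl)ethyl]-6-hydroxy-3-methylbenzoate; 15 (Z)-but-2-ene-1,4-diyl dimethyl bis(carbonate)
Product: 16 methyl 6-hydroxy-2-(2-{2-[(E)-3-(methoxycarbonyloxy)prop-1-en-1-yl]-1,3-dioxolan-2-yl}ethyl)-3-methylbenzoate
Conditions: second-generation Grubbs catalyst (H2IMes)(PCy3)Cl2Ru=CHPh (5 mol %), 15 (3 equiv), CH2Cl2, 40 °C
Reagents that add atoms: none
Why: Olefin cross-metathesis, in which the vinyl ketal (quaternary allylic carbon) does not homodimerise and reacts with the excess symmetrical alkene to give the (E)-allylic carbonate as the thermodynamic isomer.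

**Step 11**
Reactants: 16 methyl 6-hydroxy-2-(2-{2-[(E)-3-(methoxycarbonyloxy)prop-1-en-1-yl]-1,3-dioxolan-2-yl}ethyl)-3-methylbenzoate
Product: 17 methyl (9S,10S)-8,8-ethylenedioxy-3-oxo-13,14,15,16,17,18-hexanorlabda-1,4,11-trien-19-oate (C9 vinyl cis to the C10 methyl)
Conditions: [Ir(cod)Cl]2 (2.5 mol %), (R,R,Ra)-BINOL N,N-bis(1-phenylethyl)phosphoramidite (5 mol %), n-PrNH2 (pre-activation, then removed), Cs2CO3 (0.5 equiv), THF (0.02 M), 50 °C
Reagents that add atoms: none
Why: Proposed new method: the iridium–phosphoramidite metallacycle ionises the allylic carbonate to an η3-allyl complex, and the phenolate (formed by Cs2CO3, then by the released methoxide) attacks the substituted allyl terminus C9 from the face opposite to iridium through its para carbon C10, giving the C9–C10 bond and the cross-conjugated dienone with loss of CO2 and methanol; the closest known reaction type is the iridium-catalysed intramolecular asymmetric allylic dearomatisation of phenols that carry the tether at the para position and give spirocyclohexadienones. Ring B closes in a 6-exo mode with C6, C7 and C8 bridging C5 and the allyl terminus, so branched attack is also the only geometrically reasonable one, the linear terminus C12 requiring an eight-membered ring. C9 is set by the chiral ligand, which fixes the face of the allyl terminus that is attacked, and C10 is set relative to C9 by a chair-like transition state in which the allyl residue (the later vinyl group) is pseudo-equatorial and hence cis to the methyl group, which is pushed into the axial position. The step needs para- over ortho- and O-alkylation: O-attack would need an eight-membered ring, whereas the ortho carbon C4, the other neighbour of C5, belongs to the hydrogen-bonded β-oxo ester unit, so its charge is delocalised into the ester and it is shielded by the coplanar CO2Me group, while attack through C10 keeps the ester conjugated in the product. High dilution suppresses intermolecular O-allylation.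

**Step 12**
Reactants: 17 methyl (9S,10S)-8,8-ethylenedioxy-3-oxo-13,14,15,16,17,18-hexanorlabda-1,4,11-trien-19-oate
Product: 19 methyl (9S,10S)-8,8-ethylenedioxy-3-oxo-13,14,15,16,17,18-hexanorlabda-4,11-dien-19-oate, via lithium dienolate 18 (not isolated)
Conditions: LiBH(s-Bu)3 (1.05 equiv), THF, −78 °C; AcOH (1.1 equiv), −78 °C
Reagents that add atoms: none
Why: Conjugate hydride reduction of a β-unsubstituted enone: of the two enone termini only C1 carries a hydrogen (C5 is fully substituted and flanked by the quaternary C10), so hydride should add at C1 and protonation at C2 gives the 4-carbomethoxy enone.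

**Step 13**
Reactants: 19 methyl (9S,10S)-8,8-ethylenedioxy-3-oxo-13,14,15,16,17,18-hexanorlabda-4,11-dien-19-oate; 3 iodomethane
Product: 21 methyl (4S,5S,9S,10R)-8,8-ethylenedioxy-3-oxo-13,14,15,16,17-pentanorlabd-11-en-19-oate, via lithium enolate 20 (not isolated)
Conditions: Li (2.2 equiv), NH3(l)/THF, t-BuOH (1.0 equiv), −78 → −33 °C; isoprene; MeI (5 equiv), −78 °C → rt
Reagents that add atoms: iodomethane (CI)
Why: Dissolving-metal reductive alkylation of an alkylidene β-keto ester: two-electron reduction and axial protonation at C5 give the trans ring fusion (H5 anti to the C10 methyl), and the regiodefined enolate is methylated at C4 on the face opposite to the axial C10 methyl, leaving the ester axial and cis to that methyl; the isolated vinyl group and the ketal are inert.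

**Step 14**
Reactants: 21 methyl (4S,5S,9S,10R)-8,8-ethylenedioxy-3-oxo-13,14,15,16,17-pentanorlabd-11-en-19-oate
Product: 22 (3R,4R,5S,9S,10R)-8,8-ethylenedioxy-13,14,15,16,17-pentanorlabd-11-ene-3,19-diol
Conditions: LiAlH4 (3 equiv), THF, −78 °C → rt; H2O, aq NaOH
Reagents that add atoms: none
Why: LiAlH4 reduces ketone and ester, and hydride should add to C3 axially, from the face opposite to the axial C4 ester and the C10 methyl, which gives the equatorial C3 alcohol cis to the new C19 hydroxymethyl group.

**Step 15**
Reactants: 22 (3R,4R,5S,9S,10R)-8,8-ethylenedioxy-13,14,15,16,17-pentanorlabd-11-ene-3,19-diol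
Product: 24 (3R,4R,5S,9S,10R)-8,8-ethylenedioxy-13,14,15,16,17-pentanorlabdane-3,12,19-triol, via alkylborane 23 (not isolated)
Conditions: 9-BBN (3.5 equiv), THF, 0 → 40 °C; NaOH (3 M), H2O2 (30 %), 0 °C → rt
Reagents that add atoms: hydrogen peroxide (OO)
Why: Anti-Markovnikov hydroboration of the monosubstituted alkene with 9-BBN and oxidation of the C–B bond give the primary C12 alcohol, the borane consumed by the hydroxy groups being released in the oxidative work-up.

**Step 16**
Reactants: 24 (3R,4R,5S,9S,10R)-8,8-ethylenedioxy-13,14,15,16,17-pentanorlabdane-3,12,19-triol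
Product: 25 (3R,4R,5S,9S,10R)-3,12,19-trihydroxy-13,14,15,16,17-pentanorlabdan-8-one
Conditions: 2 M HCl, THF, 40 °C
Reagents that add atoms: water (O)
Why: Acid-catalysed hydrolysis of the dioxolane unmasks the C8 ketone before any acid-labile acetonide is present; C9, now α to the ketone, keeps (or equilibrates to) the favoured equatorial side chain, and the keto alcohol may equilibrate with its five-membered hemiketal.

**Step 17**
Reactants: 25 (3R,4R,5S,9S,10R)-3,12,19-trihydroxy-13,14,15,16,17-pentanorlabdan-8-one
Product: 26 (3R,4R,5S,9R,10S)-13,14,15,16-tetranorlabd-8(17)-ene-3,12,19-triol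
Conditions: Ph3PCH3Br (8 equiv), KOt-Bu (7.5 equiv), THF, 0 → 60 °C
Reagents that add atoms: methyltriphenylphosphonium bromide (C[P+](c1ccccc1)(c1ccccc1)c1ccccc1.[Br-])
Why: Wittig methylenation with excess ylide converts the hindered C8 ketone into the exocyclic alkene; the alkoxides of the three hydroxy groups are tolerated and any hemiketal reopens under the basic conditions.

**Step 18**
Reactants: 26 (3R,4R,5S,9R,10S)-13,14,15,16-tetranorlabd-8(17)-ene-3,12,19-triol
Product: 27 (3R,4R,5S,9R,10S)-3,19-O-isopropylidene-13,14,15,16-tetranorlabd-8(17)-ene-3,12,19-triol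
Conditions: Me2C(OMe)2 (5 equiv), PPTS (10 mol %), CH2Cl2, rt; aq NaHCO3
Reagents that add atoms: 2,2-dimethoxypropane (COC(C)(C)OC)
Why: Acid-catalysed transketalisation forms the six-membered acetonide of the 1,3-diol (equatorial C3 OH and C19), the only cyclic acetal available, and the work-up hydrolyses any mixed acyclic ketal at the C12 oxygen.

**Step 19**
Reactants: 27 (3R,4R,5S,9R,10S)-3,19-O-isopropylidene-13,14,15,16-tetranorlabd-8(17)-ene-3,12,19-triol
Product: 28 (3R,4R,5S,9R,10S)-3,19-(isopropylidenedioxy)-13,14,15,16-tetranorlabd-8(17)-en-12-al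
Conditions: Dess–Martin periodinane (1.3 equiv), NaHCO3, CH2Cl2, 0 °C → rt
Reagents that add atoms: none
Why: Dess–Martin oxidation of the primary alcohol to the aldehyde under buffered neutral conditions that neither move the exocyclic alkene nor touch the acetonide.

**Step 20**
Reactants: 29 (S)-4-hydroxyoxolan-2-one
Product: 30 (S)-4-[(tert-butyldimethylsilyl)oxy]oxolan-2-one
Conditions: TBSCl (1.2 equiv), imidazole (2 equiv), DMF, rt
Reagents that add atoms: tert-butyldimethylsilyl chloride (CC(C)(C)[Si](C)(C)Cl)
Why: Standard silylation protects the secondary alcohol of the commercial (S)-lactone, which supplies C14 with its final configuration, and turns that oxygen into a poor leaving group.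

**Step 21**
Reactants: 30 (S)-4-[(tert-butyldimethylsilyl)oxy]oxolan-2-one; 28 (3R,4R,5S,9R,10S)-3,19-(isopropylidenedioxy)-13,14,15,16-tetranorlabd-8(17)-en-12-al
Product: 32 (13S,14S)-14-O-(tert-butyldimethylsilyl)-12-hydroxy-12,13-dihydro-3,19-O-isopropylideneandrographolide (both C12 epimers), via lithium lactone enolate 31 (not isolated)
Conditions: LiN(i-Pr)2 (1.1 equiv), 30 (1.2 equiv), THF, −78 °C; 28, −78 °C; AcOH, −78 °C
Reagents that add atoms: none
Why: Lithium enolate aldol addition: at −78 °C the enolate of a β-silyloxy γ-lactone resists β-elimination (as in the enolate chemistry of silylated 2-deoxyribonolactones) and adds to the aldehyde anti to the silyloxy group, the configurations at C12 and C13 being irrelevant because both carbons become sp2 in step 22.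

**Step 22**
Reactants: 32 (13S,14S)-14-O-(tert-butyldimethylsilyl)-12-hydroxy-12,13-dihydro-3,19-O-isopropylideneandrographolide
Product: 34 14-O-(tert-butyldimethylsilyl)-3,19-O-isopropylideneandrographolide (12E,14S), via mesylate 33 (not isolated)
Conditions: MsCl (1.5 equiv), Et3N (3 equiv), CH2Cl2, 0 °C; DBU (2 equiv), 0 °C
Reagents that add atoms: none
Why: Mesylation of the C12 hydroxy group and base-induced E1cB elimination: the lactone enolate expels mesylate, a far better leaving group than silanolate, so the exocyclic alkene forms, and the thermodynamically preferred E geometry (C11 anti to the lactone carbonyl, as in tiglates) is expected from either C12 epimer.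

**Step 23**
Reactants: 34 14-O-(tert-butyldimethylsilyl)-3,19-O-isopropylideneandrographolide
Product: 35 3,19-O-isopropylideneandrographolide
Conditions: HF·pyridine, pyridine, THF, 0 °C → rt
Reagents that add atoms: none
Why: Fluoride-mediated cleavage of the secondary silyl ether under buffered conditions in which the acetonide, the allylic alcohol and the alkylidene lactone should be stable.

**Step 24**
Reactants: 35 3,19-O-isopropylideneandrographolide
Product: 36 14-O-acetyl-3,19-O-isopropylideneandrographolide
Conditions: Ac2O (neat), reflux, short reaction time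
Reagents that add atoms: acetic anhydride (CC(=O)OC(C)=O)
Why: Acylation of the allylic C14 alcohol with the anhydride alone, without an amine base, avoids base-induced loss of the allylic oxygen to the 11,12-didehydro-14-deoxy diene.

**Step 25**
Reactants: 36 14-O-acetyl-3,19-O-isopropylideneandrographolide
Product: 37 14-O-acetylandrographolide (3R,4R,5S,9R,10S,12E,14S), the target CNP0077248.1
Conditions: AcOH/H2O (7:3), rt
Reagents that add atoms: none
Why: Mild acid hydrolysis of the acetonide in aqueous acetic acid should leave the allylic acetate, the exocyclic alkene and the lactone intact.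

**Compound list**
1 | 2,3-dimethylbenzoic acid | Cc1cccc(C(=O)O)c1C | starting material
2 | 6-hydroxy-2,3-dimethylbenzoic acid | Cc1ccc(O)c(C(=O)O)c1C | intermediate
3 | iodomethane | CI | starting material
4 | methyl 6-methoxy-2,3-dimethylbenzoate | COC(=O)c1c(OC)ccc(C)c1C | intermediate
5 | allyl bromide | C=CCBr | starting material
6 | [3-methoxy-2-(methoxycarbonyl)-6-methylbenzyl]lithium | [Li]Cc1c(C)ccc(OC)c1C(=O)OC | intermediate
7 | methyl 2-(but-3-en-1-yl)-6-methoxy-3-methylbenzoate | C=CCCc1c(C)ccc(OC)c1C(=O)OC | intermediate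
8 | methyl 2-(but-3-en-1-yl)-6-hydroxy-3-methylbenzoate | C=CCCc1c(C)ccc(O)c1C(=O)OC | intermediate
9 | methyl 6-hydroxy-3-methyl-2-(3-oxopropyl)benzoate | O=CCCc1c(C)ccc(O)c1C(=O)OC | intermediate
10 | vinylmagnesium bromide | C=C[Mg]Br | starting material
11 | methyl 6-hydroxy-2-(3-hydroxypent-4-en-1-yl)-3-methylbenzoate (racemic) | C=CC(O)CCc1c(C)ccc(O)c1C(=O)OC | intermediate
12 | methyl 6-hydroxy-3-methyl-2-(3-oxopent-4-en-1-yl)benzoate | C=CC(=O)CCc1c(C)ccc(O)c1C(=O)OC | intermediate
13 | methyl 2-[2-(2-ethenyl-1,3-dioxolan-2-yl)ethyl]-6-hydroxy-3-methylbenzoate | C=CC1(CCc2c(C)ccc(O)c2C(=O)OC)OCCO1 | intermediate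
14 | (Z)-but-2-ene-1,4-diol | OC/C=C\CO | starting material
15 | (Z)-but-2-ene-1,4-diyl dimethyl bis(carbonate) | COC(=O)OC/C=C\COC(=O)OC | intermediate
16 | methyl 6-hydroxy-2-(2-{2-[(E)-3-(methoxycarbonyloxy)prop-1-en-1-yl]-1,3-dioxolan-2-yl}ethyl)-3-methylbenzoate (cyclisation precursor) | COC(=O)OC/C=C/C1(CCc2c(C)ccc(O)c2C(=O)OC)OCCO1 | intermediate
17 | methyl (9S,10S)-8,8-ethylenedioxy-3-oxo-13,14,15,16,17,18-hexanorlabda-1,4,11-trien-19-oate (bicyclic dienone, vinyl cis to the C10 methyl) | C=C[C@H]1[C@]2(C)C=CC(=O)C(C(=O)OC)=C2CCC13OCCO3 | intermediate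
18 | lithium C2–C3 dienolate formed from 17 by hydride addition at C1 | C=C[C@H]1[C@]2(C)CC=C([O-])C(C(=O)OC)=C2CCC13OCCO3.[Li+] | intermediate
19 | methyl (9S,10S)-8,8-ethylenedioxy-3-oxo-13,14,15,16,17,18-hexanorlabda-4,11-dien-19-oate | C=C[C@H]1[C@]2(C)CCC(=O)C(C(=O)OC)=C2CCC13OCCO3 | intermediate
20 | lithium C3–C4 enolate formed from 19 (H5 trans to the C10 methyl) | C12(OCCO1)CC[C@@H]3C(C(=O)OC)=C([O-])CC[C@@]3(C)[C@@H]2C=C.[Li+] | intermediate
21 | methyl (4S,5S,9S,10R)-8,8-ethylenedioxy-3-oxo-13,14,15,16,17-pentanorlabd-11-en-19-oate (ester cis, H5 trans to the C10 methyl) | C12(OCCO1)CC[C@@H]3[C@](C)(C(=O)OC)C(=O)CC[C@@]3(C)[C@@H]2C=C | intermediate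
22 | (3R,4R,5S,9S,10R)-8,8-ethylenedioxy-13,14,15,16,17-pentanorlabd-11-ene-3,19-diol | C12(OCCO1)CC[C@@H]3[C@](C)(CO)[C@H](O)CC[C@@]3(C)[C@@H]2C=C | intermediate
23 | B-alkyl-9-borabicyclo[3.3.1]nonane formed from 22 (boron on C12) | C12(OCCO1)CC[C@@H]3[C@](C)(CO)[C@H](O)CC[C@@]3(C)[C@@H]2CCB4C5CCCC4CCC5 | intermediate
24 | (3R,4R,5S,9S,10R)-8,8-ethylenedioxy-13,14,15,16,17-pentanorlabdane-3,12,19-triol | C12(OCCO1)CC[C@@H]3[C@](C)(CO)[C@H](O)CC[C@@]3(C)[C@@H]2CCO | intermediate
25 | (3R,4R,5S,9S,10R)-3,12,19-trihydroxy-13,14,15,16,17-pentanorlabdan-8-one | O=C1CC[C@@H]2[C@](C)(CO)[C@H](O)CC[C@@]2(C)[C@@H]1CCO | intermediate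
26 | (3R,4R,5S,9R,10S)-13,14,15,16-tetranorlabd-8(17)-ene-3,12,19-triol | C=C1CC[C@@H]2[C@](C)(CO)[C@H](O)CC[C@@]2(C)[C@@H]1CCO | intermediate
27 | (3R,4R,5S,9R,10S)-3,19-O-isopropylidene-13,14,15,16-tetranorlabd-8(17)-ene-3,12,19-triol | C=C1CC[C@@H]2[C@](C)(COC3(C)C)[C@H](O3)CC[C@@]2(C)[C@@H]1CCO | intermediate
28 | (3R,4R,5S,9R,10S)-3,19-(isopropylidenedioxy)-13,14,15,16-tetranorlabd-8(17)-en-12-al | C=C1CC[C@@H]2[C@](C)(COC3(C)C)[C@H](O3)CC[C@@]2(C)[C@@H]1CC=O | intermediate
29 | (S)-4-hydroxyoxolan-2-one ((S)-β-hydroxy-γ-butyrolactone) | O=C1C[C@H](O)CO1 | starting material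
30 | (S)-4-[(tert-butyldimethylsilyl)oxy]oxolan-2-one | O=C1C[C@H](O[Si](C)(C)C(C)(C)C)CO1 | intermediate
31 | lithium enolate of 30 | [Li+].[O-]C1=C[C@H](O[Si](C)(C)C(C)(C)C)CO1 | intermediate
32 | (13S,14S)-14-O-(tert-butyldimethylsilyl)-12-hydroxy-12,13-dihydro-3,19-O-isopropylideneandrographolide (C13 substituent trans to the silyloxy group; both C12 epimers) | C=C1CC[C@@H]2[C@](C)(COC3(C)C)[C@H](O3)CC[C@@]2(C)[C@@H]1CC(O)[C@@H]1C(=O)OC[C@H]1O[Si](C)(C)C(C)(C)C | intermediate
33 | C12 methanesulfonate of 32 | C=C1CC[C@@H]2[C@](C)(COC3(C)C)[C@H](O3)CC[C@@]2(C)[C@@H]1CC(OS(C)(=O)=O)[C@@H]1C(=O)OC[C@H]1O[Si](C)(C)C(C)(C)C | intermediate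
34 | 14-O-(tert-butyldimethylsilyl)-3,19-O-isopropylideneandrographolide (12E,14S) | C=C1CC[C@@H]2[C@](C)(COC3(C)C)[C@H](O3)CC[C@@]2(C)[C@@H]1C/C=C1/C(=O)OC[C@H]1O[Si](C)(C)C(C)(C)C | intermediate
35 | 3,19-O-isopropylideneandrographolide | C=C1CC[C@@H]2[C@](C)(COC3(C)C)[C@H](O3)CC[C@@]2(C)[C@@H]1C/C=C1/C(=O)OC[C@H]1O | intermediate
36 | 14-O-acetyl-3,19-O-isopropylideneandrographolide | C=C1CC[C@@H]2[C@](C)(COC3(C)C)[C@H](O3)CC[C@@]2(C)[C@@H]1C/C=C1/C(=O)OC[C@H]1OC(C)=O | intermediate
37 | 14-O-acetylandrographolide (3R,4R,5S,9R,10S,12E,14S), CNP0077248.1 | C=C1CC[C@@H]2[C@](C)(CO)[C@H](O)CC[C@@]2(C)[C@@H]1C/C=C1/C(=O)OC[C@H]1OC(C)=O | target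

**Step count.** Total: 25 steps. Longest linear sequence: 23 steps (steps 1–8, 10–19 and 21–25, from 1); steps 9 and 20 prepare the two side fragments.

**Steps most likely to fail**

Step 11. The ring closure may go astray through attack by the ester-bearing ortho carbon C4 or by oxygen, through slow ionisation at the allyl terminus next to the dioxolane, or through poor facial control at C9 and C10. The fallback uses two established reaction types and sets out from vinyl ketal 13. Cross-metathesis of 13 with allyltrimethylsilane (second-generation Grubbs catalyst, CH2Cl2, 40 °C) should give the allylsilane methyl 6-hydroxy-3-methyl-2-(2-{2-[(E)-3-(trimethylsilyl)prop-1-en-1-yl]-1,3-dioxolan-2-yl}ethyl)benzoate F1. Oxidative dearomatisation of F1 with PhI(OAc)2 in (CF3)2CHOH at low temperature inverts the polarity of the same bond formation: the oxidised phenol is captured at its para carbon by the γ-carbon of the tethered allylsilane, as in the hypervalent-iodine allylation of 4-alkylphenols to 4-allyl-4-alkylcyclohexadienones. This closes ring B and leaves the vinyl group on C9, but gives the dienone as a racemate, that is 17 together with its enantiomer methyl (9R,10R)-8,8-ethylenedioxy-3-oxo-13,14,15,16,17,18-hexanorlabda-1,4,11-trien-19-oate F2. Preparative chromatography on a chiral stationary phase then delivers 17, where the route is rejoined.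

Step 22. The elimination may lose selectivity: the wrong alkene geometry may form, or the silyloxy group may be expelled (directly or in a vinylogous sense after deprotonation at C11) instead of the mesylate. The fallback builds the C12=C13 bond by metathesis; it sets out from aldehyde 28 and returns at 34. Wittig methylenation of 28 (Ph3P=CH2, THF) should give the terminal alkene (3R,4R,5S,9R,10S)-3,19-(isopropylidenedioxy)-14,15,16-trinorlabda-8(17),12-diene F3. In parallel, lactone 30 is α-methylenated: its enolate (LiN(i-Pr)2, −78 °C) is aminomethylated with (CH2=NMe2)I to the Mannich base (3S,4S)-4-[(tert-butyldimethylsilyl)oxy]-3-[(dimethylamino)methyl]oxolan-2-one F4, which on quaternisation with MeI and treatment with NaHCO3 eliminates to (S)-4-[(tert-butyldimethylsilyl)oxy]-3-methylideneoxolan-2-one F5. Cross-metathesis of F3 with F5 (second-generation Hoveyda–Grubbs catalyst (H2IMes)Cl2Ru=CH(C6H4-2-O-i-Pr), CH2Cl2, 40 °C), a reaction known to give (E)-α-alkylidene γ-lactones from α-methylene lactones and terminal alkenes, should give 34; the hindered 1,1-disubstituted C8=C17 alkene is not expected to take part.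

Step 8. Ketal formation may be overtaken by conjugate addition of the glycol oxygen to the vinyl ketone or by its oligomerisation. The fallback makes the ketal before the double bond; it sets out from vinyl ketone 12 and returns at 13. Hydrobromination with concurrent ketalisation (Me3SiBr, ethylene glycol, CH2Cl2, 0 °C; HBr adds to the enone and the saturated β-bromo ketone is ketalised) should give methyl 2-{2-[2-(2-bromoethyl)-1,3-dioxolan-2-yl]ethyl}-6-hydroxy-3-methylbenzoate F6. E2 elimination of F6 with KOt-Bu (2.2 equiv, THF, 0 °C) then gives 13.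

**Further compounds**
F1 | step 11 | methyl 6-hydroxy-3-methyl-2-(2-{2-[(E)-3-(trimethylsilyl)prop-1-en-1-yl]-1,3-dioxolan-2-yl}ethyl)benzoate | C[Si](C)(C)C/C=C/C1(CCc2c(C)ccc(O)c2C(=O)OC)OCCO1
F2 | step 11 | methyl (9R,10R)-8,8-ethylenedioxy-3-oxo-13,14,15,16,17,18-hexanorlabda-1,4,11-trien-19-oate (enantiomer of 17) | C=C[C@@H]1[C@@]2(C)C=CC(=O)C(C(=O)OC)=C2CCC13OCCO3
F3 | step 22 | (3R,4R,5S,9R,10S)-3,19-(isopropylidenedioxy)-14,15,16-trinorlabda-8(17),12-diene | C=C1CC[C@@H]2[C@](C)(COC3(C)C)[C@H](O3)CC[C@@]2(C)[C@@H]1CC=C
F4 | step 22 | (3S,4S)-4-[(tert-butyldimethylsilyl)oxy]-3-[(dimethylamino)methyl]oxolan-2-one | CN(C)C[C@@H]1C(=O)OC[C@H]1O[Si](C)(C)C(C)(C)C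
F5 | step 22 | (S)-4-[(tert-butyldimethylsilyl)oxy]-3-methylideneoxolan-2-one | C=C1C(=O)OC[C@H]1O[Si](C)(C)C(C)(C)C
F6 | step 8 | methyl 2-{2-[2-(2-bromoethyl)-1,3-dioxolan-2-yl]ethyl}-6-hydroxy-3-methylbenzoate | BrCCC1(CCc2c(C)ccc(O)c2C(=O)OC)OCCO1
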